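All runs are calculated with made-up constants.

Every turn of either coupling takes one coupling partner, so partner spent equals product made, whatever the substrates do in between.

in all of them: left-handed substrate 0.20 M; right-handed substrate 0.20 M; free catalyst 9.6 mM; racemization catalyst 0.10 mM; added ligand 7.6 mM

| flask | coupling partner | remark | time |
|---|---|---|---|
| midnight | 0.44 M | the very flask that is asked about, followed so far |  |
| flask | 0.440 M |  | 12 min |

midnight run (percent of the left-handed substrate and right-handed substrate together charged)

| time / min | left-handed product / % | right-handed product / % |
|---|---|---|
| 0.500 | 7.7 | 0.4 |
| 1.50 | 19.0 | 1.4 |
| 3.00 | 30.0 | 2.5 |
| 4.00 | 35.7 | 3.8 |
| 6.00 | 43.6 | 5.1 |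

(standard deviation of a reading: 0.3 percentage points)

- free catalyst is single-handed; left-handed substrate and right-handed substrate are mirror images of each other, charged as a racemate, each of them at the stated concentration
- an excess is the difference of the two amounts in percent of their sum
- an excess is below zero if the other one leads

- left-handed product and right-handed product together, in percent of the left-handed substrate and right-handed substrate charged together, at 12 min
- excess of left-handed product over right-handed product in the product at 12 min
- whether the exchange between left-handed substrate and right-handed substrate keeps pace with the reaction: how far the product's excess at 12 min gets from its value without exchange to its value with instant exchange (above 80% keeps pace, below 20% hardly takes part, else lags behind)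

The flask asked about is the midnight run itself, followed on to 12 min. This is my own reckoning, in slow motion.

1. The rule. Call the substrates charged together over the partner charged the draw-down ratio, 0.909. The share of partner left is one minus this ratio times the yield.

2. First instants. I assume both couplings are first order in [coupling partner], and pseudo-first-order once that is frozen at its current share. Over the first 0.500 min the mean partner share is 96.3%, and the mean left-handed stock is 46.1% of the substrates charged. The first reading therefore gives a constant at full partner of 0.346 /min, as a reading.

3. Middle. Treat the left-handed stock as its charge minus the left-handed product, and the apparent constant stays flat: 0.334 /min at 0.500 min, 0.343 /min at 6.00 min. Yet the rule leaves 55.7% of the partner by then. On my assumption, a flat constant on falling [coupling partner] points to a left-handed stock that is being refilled.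

4. Size. Between 4.00 min and 6.00 min, the rate of left-handed product divided by the constant and the partner share reads a stock of 19.0% of the substrates charged. No exchange gives 10.3%, and instant exchange 27.9%.

5. End. That is about half the way for the stock at that moment. I take it as a stand-in for the way of the product's excess, between 20% and 80%, so I call the exchange lagging behind.

The forecast gives 62%, 71% and "hardly takes part", reading its last point as “hinting at weak exchange”. Here my stock reading parts from it.

The flask gives 62.8%, 79.5% and "lags behind", at 53% of the way.

    coupling partner + free catalyst + left-handed substrate → free catalyst + left-handed product (k = 110 /M²/min)
    coupling partner + free catalyst + right-handed substrate → free catalyst + right-handed product (k = 7.30 /M²/min)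
    left-handed substrate + racemization catalyst ⇌ right-handed substrate + racemization catalyst, rate k3*[racemization catalyst]*[left-handed substrate] forward; the back reaction follows from the equilibrium constant (k = 3300 /M/min)
    free catalyst + added ligand ⇌ idle complex (K = 65.0 /M, k = 630 /M/min)
    2 racemization catalyst → spent catalyst (k = 3300 /M/min)

In this flask the exchange's forward half-life as charged, 2.1 min, is longer than the first half-life of the racemization catalyst by its own pairing, 1.52 min. At 12.0 min the racemization catalyst stands at 11.2% of its charge, with left-handed substrate at 9.35% and right-handed substrate at 27.8%. The draw-down ratio leaves 42.9% of the partner here, where the flask holds 43%. In the neighbour charged with 0.18 M of partner, the ratio 2.22 on a yield of 33.9% leaves 24.6%, and that flask holds 25%.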